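**Strategy.** Everything rests on forming the benzo ring of the indole (C3a, C4, C5, C6, C7, C7a) last, onto a finished pyrrole. That ring carries heteroatoms at C4 (OMe) and C6 (Br) in a 1,3 relationship with C5 and C7 unsubstituted, the pattern a ketene and an ynol ether deliver. One operation, a photochemical Wolff rearrangement followed by (2+2) cycloaddition, ring opening and 6π closure onto pyrrole C3, makes four C–C bonds and the benzene ring and leaves a free C4 phenol beside a C6 silyl ether. The precursor is an N-SEM pyrrole bearing a diazoacetyl group at C2 and an oxazol-5-yl group at C4.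

Key step: step 6

Remark (abbreviations): SEM = [2-(trimethylsilyl)ethoxy]methyl; TIPS = triisopropylsilyl; Boc = tert-butoxycarbonyl; PhNTf2 = N-phenylbis(trifluoromethanesulfonimide).

Remark (atom mapping): pyrrole C2, C3, C4, C5 of the precursor become indole C7a, C3a, C3, C2. The diazo carbon becomes C7, the ketone carbon C4, the alkyne CH carbon C5 and the siloxy carbon C6. The target has no stereocentre; intermediates 13 and 15 are racemic and lose their single centres within step 6.

Assumption: lithium ethynolate is taken to form from 3-phenylisoxazole in the same way that lithium phenylethynolate forms from 3,4-diphenylisoxazole.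

Step 1
Reactants: 1 methyl 4-formyl-1H-pyrrole-2-carboxylate
Product: 2 methyl 4-formyl-1-SEM-1H-pyrrole-2-carboxylate
Conditions: NaH, SEMCl, DMF, 0 °C to rt
Reagents that add atoms: 2-(trimethylsilyl)ethoxymethyl chloride C[Si](C)(C)CCOCCl
Why: The pyrrole N–H, acidified by the ester and formyl groups, is deprotonated by NaH and the anion is N-alkylated by SEMCl (SN2 N-alkylation), which blocks N1 with a group that tolerates base, light and palladium.

Step 2
Reactants: 2 methyl 4-formyl-1-SEM-1H-pyrrole-2-carboxylate; 3 tosylmethyl isocyanide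
Product: 4 methyl 4-(oxazol-5-yl)-1-SEM-1H-pyrrole-2-carboxylate
Conditions: K2CO3, MeOH, reflux
Reagents that add atoms: none
Why: In the van Leusen oxazole synthesis the isocyanide anion adds to the aldehyde, the alkoxide closes onto the isocyanide carbon and loss of p-toluenesulfinate aromatizes the ring to the 5-substituted oxazole, while the methyl ester is inert in methanol.

Step 3
Reactants: 4 methyl 4-(oxazol-5-yl)-1-SEM-1H-pyrrole-2-carboxylate
Product: 5 4-(oxazol-5-yl)-1-SEM-1H-pyrrole-2-carboxylic acid
Conditions: LiOH, THF/MeOH/H2O, rt; then 1 M HCl to pH 4, 0 °C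
Reagents that add atoms: lithium hydroxide [Li+].[OH-]
Why: Ester saponification by acyl substitution should proceed cleanly because the oxazole and the SEM aminal are stable to aqueous hydroxide at room temperature and to brief cold, mildly acidic work-up.

Step 4
Reactants: 5 4-(oxazol-5-yl)-1-SEM-1H-pyrrole-2-carboxylic acid
Product: 7 2-diazo-1-[4-(oxazol-5-yl)-1-SEM-1H-pyrrol-2-yl]ethan-1-one, via acid chloride 6 (not isolated)
Conditions: (COCl)2, DMF (cat.), CH2Cl2, 0 °C to rt; evaporate; CH2N2 (excess), Et2O/THF, 0 °C
Reagents that add atoms: diazomethane C=[N+]=[N-]; oxalyl chloride O=C(Cl)C(=O)Cl (its chlorine is carried only by intermediate 6)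
Why: Acid chloride formation followed by C-acylation of diazomethane (the diazoketone stage of the Arndt–Eistert sequence) should give the diazoketone, the excess diazomethane consuming the HCl so that no chloromethyl ketone forms.

Step 5
Reactants: 8 3-phenylisoxazole; 9 chlorotriisopropylsilane
Product: 11 (triisopropylsiloxy)acetylene, via lithium ethynolate 10 (not isolated)
Conditions: LiN(iPr)2, THF, −78 to 0 °C; then 9, −78 °C to rt; distil
Reagents that add atoms: none
Why: C5-lithiation of a 5-unsubstituted 3-arylisoxazole triggers fragmentation into benzonitrile and the ynolate (base-induced isoxazole-to-ynolate cleavage), and the bulky chlorosilane silylates the ynolate on oxygen and not on carbon, as in the known O-silylation of ynolates to triisopropylsilyl ynol ethers.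

Step 6
Reactants: 7 2-diazo-1-[4-(oxazol-5-yl)-1-SEM-1H-pyrrol-2-yl]ethan-1-one; 11 (triisopropylsiloxy)acetylene
Product: 16 3-(oxazol-5-yl)-6-(triisopropylsiloxy)-1-SEM-1H-indol-4-ol, via pyrrolylketene 12 (not isolated), via cyclobutenone 13 (not isolated), via dienylketene 14 (not isolated), via cyclohexadienone 15 (not isolated)
Conditions: hν (300 nm, Pyrex), 11 (2 equiv), ClCH2CH2Cl, rt; then 80 °C
Reagents that add atoms: none
Why: Irradiation expels N2 from 7 and the pyrrolyl group migrates to the carbene carbon (Wolff rearrangement, forming C7–C7a) to give ketene 12, which adds the ynol ether in a thermal (2+2) cycloaddition to cyclobutenone 13 (forming C4–C5 and C6–C7). Warming opens 13 by reversible conrotatory four-electron electrocyclic cleavage to dienylketene 14, and the isomer with the pyrrole cis to the ketenyl carbon closes the six-membered carbocycle by disrotatory six-electron electrocyclization onto pyrrole C3 (forming C3a–C4) to give dienone 15, which enolizes to the aromatic phenol 16. The closest known reaction type is the Danheiser benzannulation in its photochemical Wolff variant, which is established for aryl and heteroaryl diazoketones with siloxyalkynes. No stereocentre survives, since the single centres of 13 and 15 are erased by ring opening and tautomerization. The step needs regiocontrol in the (2+2) event, which the polarization of the ynol ether secures (its nucleophilic CH carbon attacks the ketene carbonyl carbon, so the two oxygens end up 1,3), and site control in the closure, which is secured because N1 is blocked by SEM and C3 is the only free position next to the ketene-bearing carbon. The oxazole and SEM groups are spectators, and 300 nm light through Pyrex should limit secondary photochemistry of the product.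

Step 7
Reactants: 16 3-(oxazol-5-yl)-6-(triisopropylsiloxy)-1-SEM-1H-indol-4-ol
Product: 17 4-methoxy-3-(oxazol-5-yl)-6-(triisopropylsiloxy)-1-SEM-1H-indole
Conditions: MeI, K2CO3, acetone, rt
Reagents that add atoms: iodomethane CI
Why: Williamson O-methylation of the only free phenol should be selective because the hindered aryl TIPS ether at C6 is stable to K2CO3 in dry acetone and cannot migrate between the meta oxygens.

Step 8
Reactants: 17 4-methoxy-3-(oxazol-5-yl)-6-(triisopropylsiloxy)-1-SEM-1H-indole
Product: 19 4-methoxy-3-(oxazol-5-yl)-1-SEM-1H-indol-6-yl trifluoromethanesulfonate, via tetrabutylammonium phenoxide 18 (not isolated)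
Conditions: Bu4NF, THF, 0 °C; then PhNTf2, 0 °C to rt
Reagents that add atoms: N-phenylbis(trifluoromethanesulfonimide) O=S(=O)(N(c1ccccc1)S(=O)(=O)C(F)(F)F)C(F)(F)F
Why: Fluoride cleaves the aryl silyl ether to the C6 phenoxide, which is sulfonylated in the same flask by the mild triflating agent (desilylation then O-triflation), while the N-SEM group resists fluoride at this temperature.

Step 9
Reactants: 19 4-methoxy-3-(oxazol-5-yl)-1-SEM-1H-indol-6-yl trifluoromethanesulfonate
Product: 20 6-bromo-4-methoxy-3-(oxazol-5-yl)-1-SEM-1H-indole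
Conditions: Pd2(dba)3, t-BuBrettPhos, KBr, KF, 1,4-dioxane, 130 °C
Reagents that add atoms: potassium bromide [K+].[Br-]
Why: In the palladium-catalysed triflate-to-bromide exchange the aryl triflate adds oxidatively to zerovalent palladium, triflate is exchanged for bromide, and the very bulky biaryl phosphine forces C–Br reductive elimination; the step is placed before any iodide is present.

Step 10
Reactants: 20 6-bromo-4-methoxy-3-(oxazol-5-yl)-1-SEM-1H-indole
Product: 21 6-bromo-3-(2,4-diiodooxazol-5-yl)-4-methoxy-1-SEM-1H-indole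
Conditions: LiN(SiMe3)2 (excess), I2 (excess), THF/DMPU, −78 °C to rt
Reagents that add atoms: iodine II
Why: Oxazole lithiation–iodination should reach both positions, because the 2-lithiooxazole equilibrates with its ring-opened isocyanoenolate, which is iodinated at the carbon that becomes C4 before reclosing, and a second C2 metalation–iodination follows; the amide base is too weak to touch the aryl bromide or indole C2–H.

Step 11
Reactants: 21 6-bromo-3-(2,4-diiodooxazol-5-yl)-4-methoxy-1-SEM-1H-indole; 22 [1-(tert-butoxycarbonyl)-1H-pyrrol-2-yl]boronic acid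
Product: 23 tert-butyl 2-[5-(6-bromo-4-methoxy-1-SEM-1H-indol-3-yl)-4-iodooxazol-2-yl]-1H-pyrrole-1-carboxylate
Conditions: Pd(PPh3)4, Na2CO3, DME/H2O, 70 °C
Reagents that add atoms: none
Why: Suzuki–Miyaura coupling should occur only at the oxazole C2–I bond, the most electron-poor carbon–halogen bond and the fastest to add to zerovalent palladium, leaving the C4 iodide and the aryl bromide untouched.

Step 12
Reactants: 23 tert-butyl 2-[5-(6-bromo-4-methoxy-1-SEM-1H-indol-3-yl)-4-iodooxazol-2-yl]-1H-pyrrole-1-carboxylate
Product: 24 6-bromo-3-[4-iodo-2-(1H-pyrrol-2-yl)oxazol-5-yl]-4-methoxy-1H-indole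
Conditions: Bu4NF, THF, 65 °C
Reagents that add atoms: none
Why: Fluoride attack at silicon fragments the SEM group (β-elimination with loss of ethene and formaldehyde) and warm Bu4NF also cleaves the pyrrole N-Boc carbamate, so both nitrogens should be freed in one global deprotection that leaves the aryl halides and the methyl ether intact.

**Compound list**

1 | methyl 4-formyl-1H-pyrrole-2-carboxylate | COC(=O)c1cc(C=O)c[nH]1 | starting material
2 | methyl 4-formyl-1-SEM-1H-pyrrole-2-carboxylate | COC(=O)c1cc(C=O)cn1COCC[Si](C)(C)C | intermediate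
3 | tosylmethyl isocyanide | Cc1ccc(S(=O)(=O)C[N+]#[C-])cc1 | starting material
4 | methyl 4-(oxazol-5-yl)-1-SEM-1H-pyrrole-2-carboxylate | COC(=O)c1cc(-c2cnco2)cn1COCC[Si](C)(C)C | intermediate
5 | 4-(oxazol-5-yl)-1-SEM-1H-pyrrole-2-carboxylic acid | OC(=O)c1cc(-c2cnco2)cn1COCC[Si](C)(C)C | intermediate
6 | 4-(oxazol-5-yl)-1-SEM-1H-pyrrole-2-carbonyl chloride | O=C(Cl)c1cc(-c2cnco2)cn1COCC[Si](C)(C)C | intermediate
7 | 2-diazo-1-[4-(oxazol-5-yl)-1-SEM-1H-pyrrol-2-yl]ethan-1-one | [N-]=[N+]=CC(=O)c1cc(-c2cnco2)cn1COCC[Si](C)(C)C | intermediate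
8 | 3-phenylisoxazole | c1ccc(cc1)-c1ccon1 | starting material
9 | chlorotriisopropylsilane | CC(C)[Si](Cl)(C(C)C)C(C)C | starting material
10 | lithium ethynolate | [Li+].[O-]C#C | intermediate
11 | (triisopropylsiloxy)acetylene | C#CO[Si](C(C)C)(C(C)C)C(C)C | intermediate
12 | 2-[4-(oxazol-5-yl)-1-SEM-1H-pyrrol-2-yl]ethen-1-one (pyrrolylketene) | O=C=Cc1cc(-c2cnco2)cn1COCC[Si](C)(C)C | intermediate
13 | (±)-4-[4-(oxazol-5-yl)-1-SEM-1H-pyrrol-2-yl]-3-(triisopropylsiloxy)cyclobut-2-en-1-one | O=C1C=C(O[Si](C(C)C)(C(C)C)C(C)C)C1c1cc(-c2cnco2)cn1COCC[Si](C)(C)C | intermediate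
14 | (3E)-4-[4-(oxazol-5-yl)-1-SEM-1H-pyrrol-2-yl]-3-(triisopropylsiloxy)buta-1,3-dien-1-one (pyrrole cis to the ketenyl carbon) | O=C=C/C(O[Si](C(C)C)(C(C)C)C(C)C)=C\c1cc(-c2cnco2)cn1COCC[Si](C)(C)C | intermediate
15 | (±)-3-(oxazol-5-yl)-6-(triisopropylsiloxy)-1-SEM-1,3a-dihydro-4H-indol-4-one | O=C1C=C(O[Si](C(C)C)(C(C)C)C(C)C)C=C2N(COCC[Si](C)(C)C)C=C(-c3cnco3)C12 | intermediate
16 | 3-(oxazol-5-yl)-6-(triisopropylsiloxy)-1-SEM-1H-indol-4-ol | Oc1cc(O[Si](C(C)C)(C(C)C)C(C)C)cc2n(COCC[Si](C)(C)C)cc(-c3cnco3)c12 | intermediate
17 | 4-methoxy-3-(oxazol-5-yl)-6-(triisopropylsiloxy)-1-SEM-1H-indole | COc1cc(O[Si](C(C)C)(C(C)C)C(C)C)cc2n(COCC[Si](C)(C)C)cc(-c3cnco3)c12 | intermediate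
18 | tetrabutylammonium 4-methoxy-3-(oxazol-5-yl)-1-SEM-1H-indol-6-olate | CCCC[N+](CCCC)(CCCC)CCCC.COc1cc([O-])cc2n(COCC[Si](C)(C)C)cc(-c3cnco3)c12 | intermediate
19 | 4-methoxy-3-(oxazol-5-yl)-1-SEM-1H-indol-6-yl trifluoromethanesulfonate | COc1cc(OS(=O)(=O)C(F)(F)F)cc2n(COCC[Si](C)(C)C)cc(-c3cnco3)c12 | intermediate
20 | 6-bromo-4-methoxy-3-(oxazol-5-yl)-1-SEM-1H-indole | COc1cc(Br)cc2n(COCC[Si](C)(C)C)cc(-c3cnco3)c12 | intermediate
21 | 6-bromo-3-(2,4-diiodooxazol-5-yl)-4-methoxy-1-SEM-1H-indole | COc1cc(Br)cc2n(COCC[Si](C)(C)C)cc(-c3oc(I)nc3I)c12 | intermediate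
22 | [1-(tert-butoxycarbonyl)-1H-pyrrol-2-yl]boronic acid | CC(C)(C)OC(=O)n1cccc1B(O)O | starting material
23 | tert-butyl 2-[5-(6-bromo-4-methoxy-1-SEM-1H-indol-3-yl)-4-iodooxazol-2-yl]-1H-pyrrole-1-carboxylate | COc1cc(Br)cc2n(COCC[Si](C)(C)C)cc(-c3oc(-c4cccn4C(=O)OC(C)(C)C)nc3I)c12 | intermediate
24 | 6-bromo-3-[4-iodo-2-(1H-pyrrol-2-yl)oxazol-5-yl]-4-methoxy-1H-indole | COc1cc(Br)cc2[nH]cc(-c3oc(-c4ccc[nH]4)nc3I)c12 | target

**Step count.** Total: 12 steps. Longest linear sequence: 11 steps (steps 1–4 and 6–12); step 5 is a one-step side branch.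

**Steps most likely to fail**

1. Step 6. The oxazolylpyrrole chromophore or the indole product may degrade under irradiation, the ketene may dimerize, or the sequence may stall at the cyclobutenone. The fallback takes light out of the annulation and generates the ketene thermally. It sets out from 7: a Wolff rearrangement promoted by PhCO2Ag and Et3N in methanol should give methyl 2-[4-(oxazol-5-yl)-1-SEM-1H-pyrrol-2-yl]acetate F1. LiOH hydrolysis then gives 2-[4-(oxazol-5-yl)-1-SEM-1H-pyrrol-2-yl]acetic acid F2, and oxalyl chloride gives 2-[4-(oxazol-5-yl)-1-SEM-1H-pyrrol-2-yl]acetyl chloride F3. Slow addition of Et3N to F3 and 11 in toluene at 80–110 °C should form ketene 12 by dehydrochlorination, which passes through 13, 14 and 15 and comes back to the route at 16.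

2. Step 9. Carbon–bromine reductive elimination may be slow, so that hydrodetriflation, C–H arylation at oxazole C2 or fluoride erosion of the SEM group competes. The fallback replaces the direct exchange by an ipso substitution in two operations. It sets out from 19: stannylation with Me3SnSnMe3, Pd(PPh3)4 and LiCl in 1,4-dioxane at 100 °C should give 4-methoxy-3-(oxazol-5-yl)-1-SEM-6-(trimethylstannyl)-1H-indole F4. Bromodestannylation with N-bromosuccinimide in CH2Cl2 at −78 °C should then replace tin by bromine at the same carbon and come back to the route at 20.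

3. Step 5. The ynolate may be silylated on carbon, the terminal alkyne C–H may be deprotonated, the base may add to the benzonitrile co-product, or the volatile product may be lost on isolation. The fallback generates the ynolate by a carbenoid rearrangement instead of a heterocycle fragmentation, following the ynolate-forming stage of the Kowalski ester homologation. It sets out from 9, with ethyl formate in place of 8: dibromomethyllithium (from CH2Br2 and lithium 2,2,6,6-tetramethylpiperidide, THF, −78 °C) adds to ethyl formate, and a second equivalent of the amide base converts the adduct into lithium 2,2-dibromoethen-1-olate F5. One equivalent of n-BuLi then effects bromine–lithium exchange and a 1,2-hydride shift to lithium ethynolate 10, which 9 silylates, coming back to the route at 11.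

**Further compounds**

F1 | step 6 | methyl 2-[4-(oxazol-5-yl)-1-SEM-1H-pyrrol-2-yl]acetate | COC(=O)Cc1cc(-c2cnco2)cn1COCC[Si](C)(C)C
F2 | step 6 | 2-[4-(oxazol-5-yl)-1-SEM-1H-pyrrol-2-yl]acetic acid | OC(=O)Cc1cc(-c2cnco2)cn1COCC[Si](C)(C)C
F3 | step 6 | 2-[4-(oxazol-5-yl)-1-SEM-1H-pyrrol-2-yl]acetyl chloride | O=C(Cl)Cc1cc(-c2cnco2)cn1COCC[Si](C)(C)C
F4 | step 9 | 4-methoxy-3-(oxazol-5-yl)-1-SEM-6-(trimethylstannyl)-1H-indole | COc1cc([Sn](C)(C)C)cc2n(COCC[Si](C)(C)C)cc(-c3cnco3)c12
F5 | step 5 | lithium 2,2-dibromoethen-1-olate | [Li+].[O-]C=C(Br)Br
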